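The readings come from a simulation for an exercise; scatter was added.

A target that climbs steadily invites you to run it up to the whole charge, so test the climb first.

- Thursday's: solid substrate 0.055 M; run made earlier
- flask: solid substrate 0.11 M; time 12 h

Thursday's run (percent of the solid substrate charged)

| time / min | target / % | starting material / % | solid substrate / % |
|---|---|---|---|
| 6.00 | 0 | 14.4 | 80.6 |
| 12.0 | 0.5 | 23.1 | 64.6 |
| 30.0 | 5.6 | 42.7 | 21.1 |
| 80.0 | 22.2 | 43.1 | 0.3 |

(scatter of a reading: 0.3 percentage points)

- in percentages every species weighs as the solid substrate in it: one target counts as two
- at the start none of the solid substrate is in solution
- what has only dissolved of solid substrate counts as not reacted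
- a reading or a percentage of target counts all its forms, free or not
- the reaction counts as stopped when no species that holds the solid substrate changes by six tenths of a point or more over the second half of the time
- starting material means what is dissolved; the solid is not counted in it

- at 12 h, what has stopped the reaction, if anything has (for what has run out or reacted, a solid counts together with what of it has only dissolved) (it is still moving / all of the solid substrate has reacted / forward and back rates have come level)
- the target standing at 12 h, as a percentage of the solid substrate charged
- the starting material standing at 12 h, as a percentage of the solid substrate charged

Write a for the starting material, p for the target, both as fractions of the charge c. One target takes two starting material, so a one-way step gains as a squared. In Thursday's run p gains 0.00283 min⁻¹ from 12.0 min to 30.0 min and 0.00332 min⁻¹ from there to 80.0 min, while the squared mean of a rises from 0.108 to 0.184, a larger step than the gain makes. I read a back step in that. Setting each gain equal to f·a squared minus b·p, with f and b the forward and back coefficients and with mean p of 0.0305 and 0.139, gives f/b = 2cK, where K is the equilibrium constant, target over starting material squared in molar terms, which these scattered readings put at 16.4 M⁻¹.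

The last reading of Thursday's run leaves a gap of g = 0.798 per unit of a, which I take as an unseen form that goes with a. At level, counting the whole charge as dissolved, 1 = (1 + g)a + 2cK·a squared. For this flask my reckoning gives a = 33.3% and p = 40.1%. At Thursday's pace the solid lasts about 1.27 h and that target takes about 2.01 h, both short against 12 h, so I expect forward and back rates level.

The weak link is the mean over the first stretch of Thursday's run, where a goes from 23.1% to 42.7%. Averaging the squares instead gives 20.4 M⁻¹, and so for this flask p = 43.8%.

The forecast differs. It says it is still moving, with target 92% (82% to 95%) and starting material 6.5% (4.5% to 12%), on the ground that “No reverse step is established from the data”.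

In the flask at 12 h, forward and back rates have come level, with target 38.4% and starting material 34.8%.

    2 starting material ⇌ target (K = 14.4 M⁻¹, k = 0.00442 M⁻¹ s⁻¹)
    solid substrate ⇌ starting material, rate k2*(cs2 - [starting material]) while solid is left; crystals form when [starting material] > cs2 (solubility = 0.0620 M, k = 5.03 × 10⁻⁴ s⁻¹)
    crystals ⇌ target, rate k3*(cs3 - [target]) while solid is left; crystals form when [target] > cs3 (solubility = 43.0 mM, k = 0.0900 s⁻¹)
    starting material ⇌ dormant form (K = 0.771, k = 0.00267 s⁻¹)

Over the second half of the time no share in this flask moves: the largest change is 0 percentage points. The balance with K stands 1.7 points above this target and 1.5 points below this starting material.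

For the neighbour charged with 0.044 M, the same balance gives a = 41.7% and p = 25.1%. At 12 h that flask gives starting material 43.1% and target 23.6%.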